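**Strategy.** The ether between C4 of unit A and O6 of unit B is cut first, which reduces the target to two copies of one monomer; the lactone ring of that monomer is then cut at O2–C3 and at C4–O. The feature exploited is the cis C3–O2/C4–OH pair on the lactone ring of unit B: two oxygens on the same face of what was an (E)-propenyl group ortho to the C1 ester. A chiral aryl-λ3-iodane oxylactonization of methyl 2,4-bis(benzyloxy)-3-methoxy-6-[(E)-prop-1-enyl]benzoate closes that ring and sets C3 and C4 in one operation; Mitsunobu inversion at C4 with the O6 phenol of a second monomer then gives the trans unit A.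

Key step: step 6

Assumption: the (S,S)-configured iodane is taken to deliver the (3R,4R) lactone; should the facial sense prove opposite, its mirror image (from the other lactate enantiomer) would be used with no other change.

Remark on reagent and protection: the iodane, [2,6-bis{[(2S)-1-methoxy-1-oxopropan-2-yl]oxy}phenyl]-λ3-iodanediyl diacetate, SMILES COC(=O)[C@H](C)Oc1cccc(O[C@@H](C)C(=O)OC)c1I(OC(C)=O)OC(C)=O, is a known stoichiometric reagent prepared beforehand from methyl lactate and is not counted as a route compound. The two benzyl ethers of the precursor are left identical on purpose: once they are removed, the 8-OH is held in a hydrogen bond to the C1 carbonyl, so only O6 enters the etherification.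

**Step 1**
Reactants: 1 3,5-dihydroxy-4-methoxybenzaldehyde; 2 benzyl bromide
Product: 3 3,5-bis(benzyloxy)-4-methoxybenzaldehyde
Conditions: BnBr, K2CO3, DMF, 60 °C
Reagents that add atoms: benzyl bromide, BrCc1ccccc1
Why: Williamson etherification of both phenoxides (SN2 on benzyl bromide) should proceed cleanly, since the carbonate base leaves the aldehyde alone.

**Step 2**
Reactants: 3 3,5-bis(benzyloxy)-4-methoxybenzaldehyde
Product: 4 3,5-bis(benzyloxy)-2-bromo-4-methoxybenzaldehyde
Conditions: NBS (1 equiv), MeCN, 0 °C → rt
Reagents that add atoms: N-bromosuccinimide, O=C1CCC(=O)N1Br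
Why: Electrophilic aromatic bromination can only occur at the two equivalent free ring positions, each ortho to one benzyloxy group and para to the other, so one equivalent of reagent should give a single monobromide ortho to the formyl group.

**Step 3**
Reactants: 4 3,5-bis(benzyloxy)-2-bromo-4-methoxybenzaldehyde; 5 ethyltriphenylphosphonium bromide
Product: 6 1,3-bis(benzyloxy)-4-bromo-2-methoxy-5-[(Z)-prop-1-enyl]benzene (expected to predominate; any (E)-isomer 7 formed alongside is carried on)
Conditions: EtPPh3Br, KOtBu, THF, 0 °C → rt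
Reagents that add atoms: ethyltriphenylphosphonium bromide, CC[P+](c1ccccc1)(c1ccccc1)c1ccccc1.[Br-]
Why: Wittig olefination with the non-stabilized ethylidene ylide is reliable on aryl aldehydes and kinetically Z-selective; an alkoxide base is chosen so that the aryl bromide is not touched, and the geometry is corrected in step 4.

**Step 4**
Reactants: 6 1,3-bis(benzyloxy)-4-bromo-2-methoxy-5-[(Z)-prop-1-enyl]benzene
Product: 7 1,3-bis(benzyloxy)-4-bromo-2-methoxy-5-[(E)-prop-1-enyl]benzene
Conditions: PdCl2(MeCN)2 (5 mol %), CH2Cl2, rt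
Reagents that add atoms: none
Why: Divalent palladium catalyses Z-to-E equilibration of aryl alkenes, and the (E)-styrene is strongly preferred thermodynamically, the more so with an ortho bromine that clashes with the methyl group in the Z form; the aryl bromide is inert because no zerovalent palladium is formed.

**Step 5**
Reactants: 7 1,3-bis(benzyloxy)-4-bromo-2-methoxy-5-[(E)-prop-1-enyl]benzene; 8 methyl chloroformate
Product: 10 methyl 2,4-bis(benzyloxy)-3-methoxy-6-[(E)-prop-1-enyl]benzoate, via aryllithium 9 (not isolated)
Conditions: n-BuLi, THF, −78 °C; then cannulated into ClCO2Me, THF, −78 °C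
Reagents that add atoms: methyl chloroformate, COC(=O)Cl
Why: Bromine–lithium exchange is faster than any deprotonation at −78 °C, and inverse addition to excess chloroformate should stop at the ester because the 2,6-disubstituted benzoate resists a second addition; the alkene geometry is untouched.

**Step 6**
Reactants: 10 methyl 2,4-bis(benzyloxy)-3-methoxy-6-[(E)-prop-1-enyl]benzoate; 11 acetic acid
Product: 12 (3R,4R)-4-acetoxy-6,8-bis(benzyloxy)-7-methoxy-3-methylisochroman-1-one
Conditions: (S,S)-ArI(OAc)2 (the lactate-derived iodane of the remark), BF3·OEt2, AcOH, CH2Cl2, −80 → −40 °C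
Reagents that add atoms: acetic acid, CC(=O)O
Why: BF3·OEt2 loosens one acetate of the iodane, the cationic trivalent iodine adds to one face of the (E)-alkene while the ester carbonyl oxygen attacks C3 from the other face, placing the aryliodanyl group on benzylic C4 of a cyclic methoxy-dioxocarbenium ion; acetate then displaces the iodanyl group (it leaves as the iodoarene) with inversion, and the ion loses its O-methyl group to acetate to give the lactone. The closest known reaction type is the enantioselective endo-oxylactonization of methyl ortho-alk-1-enylbenzoates with lactate-derived chiral aryl-λ3-iodanes, a known reaction on this substrate class. The lactone ring closes in the 6-endo-trig mode, oxygen onto C3. C3 is controlled by the reagent, whose lactate arms distinguish the two alkene faces; C4 is controlled relative to C3 by the alkene geometry and the mechanism, since anti oxy-iodination followed by SN2 inversion amounts to syn addition across the (E)-alkene, hence cis (3R,4R). The step needs 6-endo rather than 5-exo closure and SN2 rather than SN1 substitution at C4: the ester carbonyl, conjugated and in the arene plane, reaches the distal carbon C3 through a six-membered transition state while iodine takes the benzylic carbon, and the positive charge of the dioxocarbenium ring beside C4 should suppress ionization there despite the alkoxy-rich arene. At these temperatures the alkene is the most nucleophilic site, so the benzyl ethers and the arene should be spared.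

**Step 7**
Reactants: 12 (3R,4R)-4-acetoxy-6,8-bis(benzyloxy)-7-methoxy-3-methylisochroman-1-one
Product: 13 (3R,4R)-6,8-bis(benzyloxy)-4-hydroxy-7-methoxy-3-methylisochroman-1-one
Conditions: K2CO3 (0.2 equiv), MeOH–CH2Cl2, 0 °C
Reagents that add atoms: none
Why: Base-catalysed transesterification should remove the alkyl acetate selectively, because the lactone is a hindered benzoate deactivated by ortho and para alkoxy donors; neither C3 nor C4 carries a hydrogen acidic enough to epimerize.

**Step 8**
Reactants: 12 (3R,4R)-4-acetoxy-6,8-bis(benzyloxy)-7-methoxy-3-methylisochroman-1-one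
Product: 14 (3R,4R)-4-acetoxy-6,8-dihydroxy-7-methoxy-3-methylisochroman-1-one
Conditions: BCl3, C6HMe5, CH2Cl2, −78 °C; MeOH quench
Reagents that add atoms: none
Why: Lewis-acid debenzylation with pentamethylbenzene as a non-basic benzyl-cation trap should cleave both aryl benzyl ethers at −78 °C, while the secondary C4 acetate (ionization disfavoured by the boron-complexed ortho carbonyl) and the C7 methyl ether react far more slowly.

**Step 9**
Reactants: 13 (3R,4R)-6,8-bis(benzyloxy)-4-hydroxy-7-methoxy-3-methylisochroman-1-one; 14 (3R,4R)-4-acetoxy-6,8-dihydroxy-7-methoxy-3-methylisochroman-1-one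
Product: 15 (3R,4R)-6-{[(3R,4S)-6,8-bis(benzyloxy)-7-methoxy-3-methyl-1-oxoisochroman-4-yl]oxy}-8-hydroxy-7-methoxy-3-methyl-1-oxoisochroman-4-yl acetate
Conditions: PPh3, DIAD, THF, 0 °C → rt
Reagents that add atoms: none
Why: In this Mitsunobu etherification the C4 oxyphosphonium ion of 13 is displaced by the 6-phenoxide of 14 in an SN2 step, which inverts C4 from R to S (trans to the C3 methyl); the 6-OH, para to the lactone carbonyl, is the acidic free phenol, the 8-OH is tied up in a hydrogen bond to C1=O, and the acetate keeps the C4 hydroxyl of 14 from being activated.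

**Step 10**
Reactants: 15 (3R,4R)-6-{[(3R,4S)-6,8-bis(benzyloxy)-7-methoxy-3-methyl-1-oxoisochroman-4-yl]oxy}-8-hydroxy-7-methoxy-3-methyl-1-oxoisochroman-4-yl acetate
Product: 16 (3R,4R)-6-{[(3R,4S)-6,8-dihydroxy-7-methoxy-3-methyl-1-oxoisochroman-4-yl]oxy}-8-hydroxy-7-methoxy-3-methyl-1-oxoisochroman-4-yl acetate
Conditions: BCl3, C6HMe5, CH2Cl2, −78 °C; MeOH quench
Reagents that add atoms: none
Why: The same Lewis-acid debenzylation as in step 8 should remove the two primary benzyl groups, whereas the secondary C4–O ether between the units, flanked by a complexed lactone carbonyl, should ionize much more slowly; the acetate is kept on so that no free benzylic alcohol meets BCl3.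

**Step 11**
Reactants: 16 (3R,4R)-6-{[(3R,4S)-6,8-dihydroxy-7-methoxy-3-methyl-1-oxoisochroman-4-yl]oxy}-8-hydroxy-7-methoxy-3-methyl-1-oxoisochroman-4-yl acetate
Product: 17 (3R,4S)-6,8-dihydroxy-4-{[(3R,4R)-4,8-dihydroxy-7-methoxy-3-methyl-1-oxoisochroman-6-yl]oxy}-7-methoxy-3-methylisochroman-1-one
Conditions: K2CO3 (excess), MeOH, 0 °C → rt, under argon; then aq. NH4Cl
Reagents that add atoms: none
Why: Base-mediated methanolysis should cleave the only alkyl acetate; both lactone carbonyls are deactivated by their peri phenoxides and no stereocenter bears an acidic hydrogen, so all four centers stay as set.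

**Compound list**

1 | 3,5-dihydroxy-4-methoxybenzaldehyde | O=Cc1cc(O)c(OC)c(O)c1 | starting material
2 | benzyl bromide | BrCc1ccccc1 | starting material
3 | 3,5-bis(benzyloxy)-4-methoxybenzaldehyde | O=Cc1cc(OCc2ccccc2)c(OC)c(OCc2ccccc2)c1 | intermediate
4 | 3,5-bis(benzyloxy)-2-bromo-4-methoxybenzaldehyde | O=Cc1cc(OCc2ccccc2)c(OC)c(OCc2ccccc2)c1Br | intermediate
5 | ethyltriphenylphosphonium bromide | CC[P+](c1ccccc1)(c1ccccc1)c1ccccc1.[Br-] | starting material
6 | 1,3-bis(benzyloxy)-4-bromo-2-methoxy-5-[(Z)-prop-1-enyl]benzene | C/C=C\c1cc(OCc2ccccc2)c(OC)c(OCc2ccccc2)c1Br | intermediate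
7 | 1,3-bis(benzyloxy)-4-bromo-2-methoxy-5-[(E)-prop-1-enyl]benzene | C/C=C/c1cc(OCc2ccccc2)c(OC)c(OCc2ccccc2)c1Br | intermediate
8 | methyl chloroformate | COC(=O)Cl | starting material
9 | {2,4-bis(benzyloxy)-3-methoxy-6-[(E)-prop-1-enyl]phenyl}lithium (not isolated) | [Li]c1c(/C=C/C)cc(OCc2ccccc2)c(OC)c1OCc1ccccc1 | intermediate
10 | methyl 2,4-bis(benzyloxy)-3-methoxy-6-[(E)-prop-1-enyl]benzoate | COC(=O)c1c(/C=C/C)cc(OCc2ccccc2)c(OC)c1OCc1ccccc1 | intermediate
11 | acetic acid | CC(=O)O | starting material
12 | (3R,4R)-4-acetoxy-6,8-bis(benzyloxy)-7-methoxy-3-methylisochroman-1-one | COc1c(OCc2ccccc2)cc2c(c1OCc1ccccc1)C(=O)O[C@H](C)[C@@H]2OC(C)=O | intermediate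
13 | (3R,4R)-6,8-bis(benzyloxy)-4-hydroxy-7-methoxy-3-methylisochroman-1-one | COc1c(OCc2ccccc2)cc2c(c1OCc1ccccc1)C(=O)O[C@H](C)[C@@H]2O | intermediate
14 | (3R,4R)-4-acetoxy-6,8-dihydroxy-7-methoxy-3-methylisochroman-1-one | COc1c(O)cc2c(c1O)C(=O)O[C@H](C)[C@@H]2OC(C)=O | intermediate
15 | (3R,4R)-6-{[(3R,4S)-6,8-bis(benzyloxy)-7-methoxy-3-methyl-1-oxoisochroman-4-yl]oxy}-8-hydroxy-7-methoxy-3-methyl-1-oxoisochroman-4-yl acetate | COc1c(OCc2ccccc2)cc2c(c1OCc1ccccc1)C(=O)O[C@H](C)[C@H]2Oc1cc2c(c(O)c1OC)C(=O)O[C@H](C)[C@@H]2OC(C)=O | intermediate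
16 | (3R,4R)-6-{[(3R,4S)-6,8-dihydroxy-7-methoxy-3-methyl-1-oxoisochroman-4-yl]oxy}-8-hydroxy-7-methoxy-3-methyl-1-oxoisochroman-4-yl acetate | COc1c(O)cc2c(c1O)C(=O)O[C@H](C)[C@H]2Oc1cc2c(c(O)c1OC)C(=O)O[C@H](C)[C@@H]2OC(C)=O | intermediate
17 | (3R,4S)-6,8-dihydroxy-4-{[(3R,4R)-4,8-dihydroxy-7-methoxy-3-methyl-1-oxoisochroman-6-yl]oxy}-7-methoxy-3-methylisochroman-1-one | COc1c(O)cc2c(c1O)C(=O)O[C@H](C)[C@H]2Oc1cc2c(c(O)c1OC)C(=O)O[C@H](C)[C@@H]2O | target

**Step count and risk**

Total steps: 11. Longest linear sequence: 10 (steps 1–7, 9, 10, 11; step 8 is the side branch from 12).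

Steps most likely to fail:

1. Step 6. The reagent may discriminate the two alkene faces poorly on this crowded, alkoxy-rich benzoate. Fallback (resolution in place of induction): setting out from 10, the same ring closure would be run with achiral PhI(OAc)2, BF3·OEt2 and AcOH in CH2Cl2. This should give the racemic cis acetate, that is 12 mixed with its mirror image (3S,4S)-4-acetoxy-6,8-bis(benzyloxy)-7-methoxy-3-methylisochroman-1-one F1. Enantioselective enzymatic butanolysis (Candida antarctica lipase B, n-BuOH, MTBE, 30 °C) is expected, by the usual preference of this lipase for cyclic benzylic substrates (to be confirmed), to cleave the (4S)-acetate to (3S,4S)-6,8-bis(benzyloxy)-4-hydroxy-7-methoxy-3-methylisochroman-1-one F2. F2 would be separated by chromatography from unreacted 12, where the route is rejoined. Should the enzyme prefer the other antipode, the alcohol obtained is 13 itself and F1 is what remains.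

2. Step 9. Formation of the oxyphosphonium ion at the hindered cis C4 alcohol may be slow, so that the betaine is consumed in side reactions and conversion stalls. Fallback (preformed leaving group and Williamson displacement): setting out from 13, MsCl and Et3N in CH2Cl2 at −20 °C would give (3R,4R)-6,8-bis(benzyloxy)-7-methoxy-3-methyl-1-oxoisochroman-4-yl methanesulfonate F3. F3 would be displaced with inversion by the cesium 6-phenoxide of 14 (Cs2CO3, 1 equiv, DMF, 0 °C → rt), coming back to the route at 15.

3. Step 10. BCl3 may also cleave the benzylic C4–O ether between the units, or the C7 methyl ether once it is flanked by two boron-bound oxygens. Fallback (change of phenol protection before the coupling, so that no Lewis acid meets the dimer): setting out from 13, hydrogenolysis (H2, 10% Pd/C, EtOAc, rt; the free benzylic alcohol is far less prone to hydrogenolysis than a benzyl aryl ether) would give (3R,4R)-4,6,8-trihydroxy-7-methoxy-3-methylisochroman-1-one F4. TBSCl (1 equiv) and imidazole in DMF at 0 °C should silylate only the unchelated, most acidic O6 phenol and give (3R,4R)-6-(tert-butyldimethylsilyloxy)-4,8-dihydroxy-7-methoxy-3-methylisochroman-1-one F5. Mitsunobu coupling of F5 with 14 under the conditions of step 9 would give (3R,4R)-6-{[(3R,4S)-6-(tert-butyldimethylsilyloxy)-8-hydroxy-7-methoxy-3-methyl-1-oxoisochroman-4-yl]oxy}-8-hydroxy-7-methoxy-3-methyl-1-oxoisochroman-4-yl acetate F6. K2CO3 in MeOH would then remove the aryl silyl ether and the acetate together, coming back to the route at 17.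

**Further compounds**

F1 | step 6 | (3S,4S)-4-acetoxy-6,8-bis(benzyloxy)-7-methoxy-3-methylisochroman-1-one | COc1c(OCc2ccccc2)cc2c(c1OCc1ccccc1)C(=O)O[C@@H](C)[C@H]2OC(C)=O
F2 | step 6 | (3S,4S)-6,8-bis(benzyloxy)-4-hydroxy-7-methoxy-3-methylisochroman-1-one | COc1c(OCc2ccccc2)cc2c(c1OCc1ccccc1)C(=O)O[C@@H](C)[C@H]2O
F3 | step 9 | (3R,4R)-6,8-bis(benzyloxy)-7-methoxy-3-methyl-1-oxoisochroman-4-yl methanesulfonate | COc1c(OCc2ccccc2)cc2c(c1OCc1ccccc1)C(=O)O[C@H](C)[C@@H]2OS(C)(=O)=O
F4 | step 10 | (3R,4R)-4,6,8-trihydroxy-7-methoxy-3-methylisochroman-1-one | COc1c(O)cc2c(c1O)C(=O)O[C@H](C)[C@@H]2O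
F5 | step 10 | (3R,4R)-6-(tert-butyldimethylsilyloxy)-4,8-dihydroxy-7-methoxy-3-methylisochroman-1-one | COc1c(O[Si](C)(C)C(C)(C)C)cc2c(c1O)C(=O)O[C@H](C)[C@@H]2O
F6 | step 10 | (3R,4R)-6-{[(3R,4S)-6-(tert-butyldimethylsilyloxy)-8-hydroxy-7-methoxy-3-methyl-1-oxoisochroman-4-yl]oxy}-8-hydroxy-7-methoxy-3-methyl-1-oxoisochroman-4-yl acetate | COc1c(O[Si](C)(C)C(C)(C)C)cc2c(c1O)C(=O)O[C@H](C)[C@H]2Oc1cc2c(c(O)c1OC)C(=O)O[C@H](C)[C@@H]2OC(C)=O
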